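If both roads from substrate end in a product, reckon the end state first. Each substrate consumes one reagent by either road, and substrate is the limiting reagent, so reagent ends at 16.7% of its charge and open intermediate ends at nil. What is asked is how far each flask has come at the reading.

common to all: free catalyst 2.0 µM
- winter: substrate 2.0 mM; reagent 2.40 mM; time 6.0 min; a closed flask charged with all of it at once and left for 6.0 min
- midnight: substrate 2.0 mM (fed, over 6.00 min); reagent 2.40 mM; time 6.0 min; a stirred flask in which substrate is dosed at a steady rate over 6.00 min without added volume, worked up at 6.0 min
- spring: substrate 2.0 mM; reagent 2.40 mM (fed, over 6.00 min); time 6.0 min; a stirred flask in which reagent is dosed at a steady rate over 6.00 min without added volume, worked up at 6.0 min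
- dawn: substrate 2.0 mM; reagent 2.40 mM; a single well-mixed tank run continuously and read at steady state, 6.0 min in it on average

1. the set-up with the highest amount of open intermediate at the outlet or at the end, in percent of the substrate put in ("none" if the first two lie within 2 percentage points) (winter / midnight / spring / dawn / none)
2. amount of open intermediate at the outlet or at the end, in percent of the substrate put in, winter
3. amount of open intermediate at the outlet or at the end, in percent of the substrate put in, midnight
4. amount of open intermediate at the outlet or at the end, in percent of the substrate put in, spring
5. amount of open intermediate at the outlet or at the end, in percent of the substrate put in, dawn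

    substrate + free catalyst → free catalyst + open intermediate (k1 = 8710 M⁻¹ s⁻¹)
    free catalyst + open intermediate ⇌ catalyst intermediate (K2 = 863 M⁻¹, k2 = 1.25 × 10⁵ M⁻¹ s⁻¹)
    reagent + catalyst intermediate → free catalyst + target (k3 = 4530 M⁻¹ s⁻¹)
    substrate + reagent → uncatalysed product (k4 = 3.94 M⁻¹ s⁻¹)

Step 2 returns faster than step 3 drains, so treat the bound form as in equilibrium with open intermediate. Then define the drain time, a pseudo-first-order lifetime of open intermediate, as (1 + K2·c(open intermediate)) divided by k3·K2·c(reagent) times the catalyst charge, both forms counted. With the reagent charge and little open intermediate it is 0.888 min.

Set up three more rows:

- Winter after the burst: substrate half-lives are short against the run, and 64.8% of it opens at charged rates, which gives 2.66 min.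
- Winter near the end state, with reagent at its floor: 5.33 min.
- Spring mid-dose, with half the reagent dosed, none of it counted as spent, and the whole substrate charge taken as open: 4.84 min.

Read the rows downward. The floor row is about as long as the run, so expect winter to be unfinished at the reading. Averaging its two rows leaves 14.4%. The spring row is longer than the winter burst row, so commit to spring holding more than winter. The reckoning stops there for midnight and dawn, and it gives no number for spring.

The forecast gave winter 13%, midnight 22%, spring 35% and dawn 20%, with spring best, by “starving the flask of reagent”.

The simulation gives winter 12.9%, midnight 20.4%, spring 36.4% and dawn 20.3%, so spring is best.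

Now take the spring flask read at 10 min. At 6.00 min spring holds 36.4% open intermediate and its reagent stands at 48.0% of charge, so the drain time is 3.01 min. Average it with the floor row, as for winter, and decay 36.4% over the extra 4.00 min: the estimate is 13.9%. That flask reads 12.3% open intermediate, with target at 75.6%.

All constants were drawn at random within sensible limits; no experiment stands behind them.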